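The whole plan rests on cutting two C–N bonds, N14–C10 and N1–C6. This turns the C6–C10 bond back into the C5=C4 bond of an aromatic 2-aminoimidazole. That bond is the feature exploited. It is common to the imidazoline and ketopiperazine rings, C10 also belongs to the pyrrolidine ring, and its two carbons carry all four ring nitrogens (N1, N7, N9, N14). A single two-electron oxidation of achiral, open-chain 1-N-methyldihydrooroidin (1-methyl-2-aminoimidazole, C4 propyl chain, terminal 4,5-dibromopyrrole-2-carboxamide), held in a chiral phosphate ion pair, should close both rings and set both stereocentres. The imidazole is built with its N-methyl group already in place.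

Key step: step 4

Remark (numbering): phakellin numbering is used: pyrrole N1, C2(Br), C3(Br), C4(H), C5; aminal CH C6; N7(Me); guanidine C8; N9; quaternary C10; C11–C13; lactam N14; carbonyl C15. The target SMILES reads as (6S,10R) with N1 and N14 on one face of the imidazoline ring and H-6 and C11 on the other (cis fusion).

Remark (assumption): the sense of induction of the phosphate cannot be derived with certainty. The two antipodes of TRIP are equally available, and the one that gives the levorotatory series is used.

Remark (assumption): tert-butyl dimethylcarbamate is taken as a catalogue compound. Otherwise Boc2O and dimethylamine give it in one trivial operation.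

Remark (design): late N-methylation of a carbamate-protected 2-aminoimidazole is avoided. Acylguanidine condensations place the carbamate on the ring nitrogen next to C5–H, so alkylation would fall on the nitrogen beside the side chain (later N9). A 3-chloropropyl-2-aminoimidazole can also alkylate itself at N3. The methyl group and the side-chain nitrogen are therefore both built in before the ring is made.

Step 1
Reactants: 1 tert-butyl dimethylcarbamate; 2 tert-butyl 2-oxopyrrolidine-1-carboxylate (N-Boc-2-pyrrolidinone)
Product: 4 tert-butyl N-{5-[(tert-butoxycarbonyl)amino]-2-oxopentyl}-N-methylcarbamate, via lithiomethyl carbamate 3 (not isolated)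
Conditions: 1, s-BuLi, TMEDA, Et2O, −78 °C; then 2, −78 °C; aq NH4Cl
Reagents that add atoms: none
Why: Dipole-stabilised α-lithiation of an N-Boc methyl group gives 3, which adds to the activated lactam carbonyl of 2 (organolithium ring-opening acylation of an N-Boc lactam), and the cold tetrahedral adduct and its readily enolised ketone resist a second addition.

Step 2
Reactants: 4 tert-butyl N-{5-[(tert-butoxycarbonyl)amino]-2-oxopentyl}-N-methylcarbamate
Product: 6 4-(3-aminopropyl)-1-methyl-1H-imidazol-2-amine dihydrochloride, via aminoketone dihydrochloride 5 (not isolated)
Conditions: 4 M HCl/dioxane, rt, evaporate; then H2NCN, H2O, pH 4.5, 95 °C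
Reagents that add atoms: hydrogen chloride (Cl); cyanamide (NC#N)
Why: Acidolysis removes both Boc groups and a Marckwald-type cyanamide condensation follows, in which only the weakly basic α-keto methylamine is free enough at pH 4.5 to add to cyanamide, the N-methylguanidine closes on the ketone (or on its reversibly formed pyrrolinium form) and aromatises, and the methyl group necessarily ends on the ring nitrogen next to C5–H.

Step 3
Reactants: 6 4-(3-aminopropyl)-1-methyl-1H-imidazol-2-amine dihydrochloride; 7 4,5-dibromo-2-(trichloroacetyl)pyrrole
Product: 8 1-N-methyldihydrooroidin, N-[3-(2-amino-1-methyl-1H-imidazol-4-yl)propyl]-4,5-dibromo-1H-pyrrole-2-carboxamide (free base)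
Conditions: Na2CO3, DMF, rt
Reagents that add atoms: none
Why: In this haloform-type acyl transfer the trichloromethyl ketone acylates the primary alkylamine with loss of chloroform, while the 2-amino group, being part of a delocalised guanidine, is far less nucleophilic and should stay free.

Step 4
Reactants: 8 1-N-methyldihydrooroidin
Product: 11 (−)-7-N-methyldibromophakellin (6S,10R), via phosphate ion pair 9 (not isolated), via spiro bromide 10 (not isolated)
Conditions: TRIP (1.05 equiv, whichever enantiomer delivers the (6S,10R) product), 4 Å MS, CH2Cl2/PhMe, rt → −40 °C, dark; NBS (1.0 equiv), −40 °C; then Cs2CO3, −40 → 0 °C; extraction into dil. HCl, then Na2CO3 (TRIP recovered from the organic layer)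
Reagents that add atoms: none
Why: Proposed new method: the phosphoric acid protonates 8 to the contact ion pair 9, whose phosphate oxygens hold N9–H and the adjacent exocyclic N–H (the methyl group blocks the N7 side, so one binding mode remains) and pass that proton on to the departing succinimide while NBS transfers Br+ to C6, the unsubstituted ring carbon whose attack spreads the charge over N7–C8–NH2 and the C10=N9 bond. The amide nitrogen N14, hydrogen-bonded to the same phosphate, adds to C10 anti to bromine in a 5-exo-trig closure (pyrrolidine ring) to give 10; carbonate then deprotonates the acidic dibromopyrrole N–H, the N7 lone pair loosens the C6–Br bond, and N1 closes the ketopiperazine ring 6-exo-trig. The closest known reaction types are the racemic halogen-triggered, base-completed cyclisation of dihydrooroidin-type 2-aminoimidazoles and the chiral-phosphate-controlled bromocyclisation of alkenes by amide nucleophiles, and their union on a heteroaromatic C=C bond has not been shown. C10 is reagent-controlled: the anchored phosphate also accepts the N14–H hydrogen bond, its 3,3'-aryl walls should allow this arrangement on one face of the flat cation only, and this C–N bond formation fixes the absolute configuration. C6 is substrate-controlled: the short N14–C15–C5–N1 tether reaches C6 only from the face N14 already occupies, which is also the rear of the C–Br bond, so only the cis-fused tetracycle can form. The step needs imidazole-over-pyrrole bromination (the pyrrole carries two bromines and an acyl group), N- over O-attack of the amide (five- against seven-membered ring) and N1 over C4 closure (secured by the pyrrolide anion at low temperature), and adding the base cold limits reversible opening of the C10 aminal before the second ring locks it.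

Compound list
1 | tert-butyl dimethylcarbamate | CN(C)C(=O)OC(C)(C)C | starting material
2 | tert-butyl 2-oxopyrrolidine-1-carboxylate | O=C1CCCN1C(=O)OC(C)(C)C | starting material
3 | tert-butyl (lithiomethyl)(methyl)carbamate | [Li]CN(C)C(=O)OC(C)(C)C | intermediate
4 | tert-butyl N-{5-[(tert-butoxycarbonyl)amino]-2-oxopentyl}-N-methylcarbamate | CN(CC(=O)CCCNC(=O)OC(C)(C)C)C(=O)OC(C)(C)C | intermediate
5 | 5-amino-1-(methylamino)pentan-2-one dihydrochloride | CNCC(=O)CCCN.Cl.Cl | intermediate
6 | 4-(3-aminopropyl)-1-methyl-1H-imidazol-2-amine dihydrochloride | Cn1cc(CCCN)nc1N.Cl.Cl | intermediate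
7 | 4,5-dibromo-2-(trichloroacetyl)pyrrole | O=C(c1cc(Br)c(Br)[nH]1)C(Cl)(Cl)Cl | starting material
8 | 1-N-methyldihydrooroidin | Cn1cc(CCCNC(=O)c2cc(Br)c(Br)[nH]2)nc1N | intermediate
9 | 1-N-methyldihydrooroidinium 3,3'-bis(2,4,6-triisopropylphenyl)-1,1'-binaphthyl-2,2'-diyl phosphate (axial chirality is not expressible in SMILES) | Cn1cc(CCCNC(=O)c2cc(Br)c(Br)[nH]2)[nH+]c1N.[O-]P1(=O)Oc2c(-c4c(C(C)C)cc(C(C)C)cc4C(C)C)cc3ccccc3c2-c2c(O1)c(-c4c(C(C)C)cc(C(C)C)cc4C(C)C)cc1ccccc21 | intermediate
10 | [(4R,5R)-2-amino-4-bromo-3-methyl-1,3,6-triazaspiro[4.4]non-1-en-6-yl](4,5-dibromo-1H-pyrrol-2-yl)methanone, Br anti to the acylated nitrogen, written neutral | CN1C(N)=N[C@@]2(CCCN2C(=O)c2cc(Br)c(Br)[nH]2)[C@H]1Br | intermediate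
11 | (−)-7-N-methyldibromophakellin, (6S,10R) | CN1C(N)=N[C@]23CCCN2C(=O)c2cc(Br)c(Br)n2[C@H]13 | target

Total step count: 4
Longest linear sequence: 4 (1 → 4 → 6 → 8 → 11)

Steps most likely to fail

Step 4 (the only step beyond known chemistry). Three things could go wrong. Facial discrimination in the ion pair may be poor. The C10 configuration may erode through reversible aminal opening before the second closure. Proton loss with rearomatisation may compete with capture by N14. The fallback gives up asymmetric induction and uses the known racemic halogen/base protocol of this compound class followed by resolution. Setting out from 8, bromine in acetic acid should give racemic spiro bromide F1. Potassium tert-butoxide in tert-butanol should close it to racemic 7-N-methyldibromophakellin F2. Preparative HPLC on a polysaccharide chiral stationary phase then separates the enantiomers. The levorotatory one rejoins the route at 11, and the dextrorotatory enantiomer F3 is set aside.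

Step 1. The strongly basic organolithium may deprotonate the lactam α-position instead of adding to the carbonyl, or it may attack the carbamate carbonyl. The fallback introduces the C1 unit and the nitrogen separately with much less basic reagents. Setting out from 2, dimethylsulfoxonium methylide (Me3S(O)I, KOt-Bu, THF) should open the lactam to tert-butyl [5-(dimethyl-oxo-λ6-sulfanylidene)-4-oxopentyl]carbamate F4. One equivalent of HCl in warm THF converts this into tert-butyl (5-chloro-4-oxopentyl)carbamate F5. Excess methylamine in THF at 0 °C gives tert-butyl [5-(methylamino)-4-oxopentyl]carbamate F6. After the volatile amine is stripped off, Boc2O caps F6 in the same flask and the sequence rejoins the route at 4.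

Step 2. The free α-aminoketone may self-condense, material may be lost through the cyclic imine of the unprotected distal amine, or guanylation may occur at the wrong nitrogen. The fallback keeps the distal nitrogen masked as an imide until the heterocycle exists. Setting out from 1, the lithio species 3 is acylated with commercial 4-chloro-N-methoxy-N-methylbutanamide (Weinreb ketone synthesis) to tert-butyl (5-chloro-2-oxopentyl)(methyl)carbamate F7. Gabriel alkylation of potassium phthalimide (DMF, cat. NaI) gives tert-butyl [5-(1,3-dioxoisoindolin-2-yl)-2-oxopentyl](methyl)carbamate F8. HCl in dioxane releases 2-[5-(methylamino)-4-oxopentyl]isoindoline-1,3-dione hydrochloride F9. This is condensed with cyanamide at pH 4.5 to 2-[3-(2-amino-1-methyl-1H-imidazol-4-yl)propyl]isoindoline-1,3-dione hydrochloride F10. Hydrazinolysis in ethanol followed by HCl rejoins the route at 6.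

Further compounds
F1 | step 4 | racemic (2-amino-4-bromo-3-methyl-1,3,6-triazaspiro[4.4]non-1-en-6-yl)(4,5-dibromo-1H-pyrrol-2-yl)methanone | CN1C(N)=NC2(CCCN2C(=O)c2cc(Br)c(Br)[nH]2)C1Br
F2 | step 4 | racemic cis-fused 7-N-methyldibromophakellin | CN1C(N)=NC23CCCN2C(=O)c2cc(Br)c(Br)n2C13
F3 | step 4 | (+)-7-N-methyldibromophakellin, (6R,10S) | CN1C(N)=N[C@@]23CCCN2C(=O)c2cc(Br)c(Br)n2[C@@H]13
F4 | step 1 | tert-butyl [5-(dimethyl-oxo-λ6-sulfanylidene)-4-oxopentyl]carbamate | CS(C)(=O)=CC(=O)CCCNC(=O)OC(C)(C)C
F5 | step 1 | tert-butyl (5-chloro-4-oxopentyl)carbamate | ClCC(=O)CCCNC(=O)OC(C)(C)C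
F6 | step 1 | tert-butyl [5-(methylamino)-4-oxopentyl]carbamate | CNCC(=O)CCCNC(=O)OC(C)(C)C
F7 | step 2 | tert-butyl (5-chloro-2-oxopentyl)(methyl)carbamate | CN(CC(=O)CCCCl)C(=O)OC(C)(C)C
F8 | step 2 | tert-butyl [5-(1,3-dioxoisoindolin-2-yl)-2-oxopentyl](methyl)carbamate | CN(CC(=O)CCCN1C(=O)c2ccccc2C1=O)C(=O)OC(C)(C)C
F9 | step 2 | 2-[5-(methylamino)-4-oxopentyl]isoindoline-1,3-dione hydrochloride | CNCC(=O)CCCN1C(=O)c2ccccc2C1=O.Cl
F10 | step 2 | 2-[3-(2-amino-1-methyl-1H-imidazol-4-yl)propyl]isoindoline-1,3-dione hydrochloride | Cn1cc(CCCN2C(=O)c3ccccc3C2=O)nc1N.Cl
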